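**Retrosynthetic overview**
1. Target 14 comes from phenol 12 by O-methylation at C4′ and removal of three methoxymethyl (MOM) ethers. The strategy rests on the 1,1-dimethylallyl group at C5′ of ring B, whose quaternary carbon is bonded to the ring ortho to the C4′ oxygen.
2. Key disconnection: the C5′–C(CH3)2 bond, made by aromatic Claisen rearrangement of the C4′ O-prenyl ether 10 on the finished isoflavanone.
3. Ring C of 10 is disconnected at C3–C4 (carbene-catalysed crossed benzoin of keto-aldehyde 9, which sets C3) and at O1–C2 (phenol 8 plus bromoketone 6).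
4. 6 comes from gallacetophenone 1 (4-O-prenylation, MOM protection, α-bromination through a silyl enol ether); 8 comes from 2,4-dihydroxybenzaldehyde 7.
5. Ring order: rings A and B are bought, ring C is the only ring formed (step 6), and no ring is formed afterwards.

Key step: step 7

Assumption: the (5aR,10bS) antipode of the aminoindanol-derived triazolium salt is taken to give the (3R) ketol; the sense of induction is to be checked on a first small batch and the (5aS,10bR) antipode used if it turns out opposite.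

**Route**

Step 1
Reactants: 1 2,3,4-trihydroxyacetophenone (gallacetophenone); 2 prenyl bromide (1-bromo-3-methylbut-2-ene)
Product: 3 1-{2,3-dihydroxy-4-[(3-methylbut-2-en-1-yl)oxy]phenyl}ethan-1-one
Conditions: 2 (1.05 equiv), NaHCO3 (1.2 equiv), DMF, 40 °C
Reagents that add atoms: none
Why: Williamson ether synthesis under a weak base, in which the C4 hydroxyl (para to the acetyl group) is the most acidic and the C2 hydroxyl is held in a hydrogen bond to the carbonyl, so one equivalent of the allylic bromide should alkylate O4 selectively by SN2.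

Step 2
Reactants: 3 1-{2,3-dihydroxy-4-[(3-methylbut-2-en-1-yl)oxy]phenyl}ethan-1-one
Product: 4 1-{2,3-bis(methoxymethoxy)-4-[(3-methylbut-2-en-1-yl)oxy]phenyl}ethan-1-one
Conditions: NaH (2.3 equiv), MOMCl (2.6 equiv), DMF, 0 °C to rt, argon
Reagents that add atoms: chloromethyl methyl ether, COCCl
Why: MOM protection by Williamson-type alkylation, in which the bis-phenoxide formed with NaH (including the hydrogen-bonded C2 phenol) reacts with the very reactive chloromethyl ether faster than the ketone is enolised.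

Step 3
Reactants: 4 1-{2,3-bis(methoxymethoxy)-4-[(3-methylbut-2-en-1-yl)oxy]phenyl}ethan-1-one
Product: 6 2-bromo-1-{2,3-bis(methoxymethoxy)-4-[(3-methylbut-2-en-1-yl)oxy]phenyl}ethan-1-one, via silyl enol ether 5 (not isolated)
Conditions: LiN(SiMe3)2 (1.1 equiv), THF, −78 °C; Me3SiCl (1.2 equiv); then NBS (1.05 equiv), −78 to 0 °C
Reagents that add atoms: N-bromosuccinimide, O=C1CCC(=O)N1Br (bromine in 6); chlorotrimethylsilane, C[Si](C)(C)Cl (silyl group in 5 only)
Why: α-Bromination through a silyl enol ether, in which kinetic enolisation of the methyl ketone and O-silylation give 5, which NBS brominates at carbon much faster than it attacks the prenyl double bond or the ring, and no HBr is released that could cleave the acetals.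

Step 4
Reactants: 7 2,4-dihydroxybenzaldehyde
Product: 8 2-hydroxy-4-(methoxymethoxy)benzaldehyde
Conditions: MOMCl (1.05 equiv), K2CO3 (1.1 equiv), acetone, 0 °C to rt
Reagents that add atoms: chloromethyl methyl ether, COCCl
Why: Selective MOM protection, in which the C2 hydroxyl is hydrogen-bonded to the formyl group so that the more acidic, unchelated C4 phenoxide is alkylated first by one equivalent of reagent.

Step 5
Reactants: 6 2-bromo-1-{2,3-bis(methoxymethoxy)-4-[(3-methylbut-2-en-1-yl)oxy]phenyl}ethan-1-one; 8 2-hydroxy-4-(methoxymethoxy)benzaldehyde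
Product: 9 2-(2-{2,3-bis(methoxymethoxy)-4-[(3-methylbut-2-en-1-yl)oxy]phenyl}-2-oxoethoxy)-4-(methoxymethoxy)benzaldehyde
Conditions: K2CO3 (1.5 equiv), acetone, rt
Reagents that add atoms: none
Why: Williamson ether synthesis, in which the phenoxide of 8 displaces the activated α-bromide of 6 by SN2 at room temperature, mild enough to hold back aldol condensation of the product to a 2-aroylbenzofuran (Rap–Stoermer reaction).

Step 6
Reactants: 9 2-(2-{2,3-bis(methoxymethoxy)-4-[(3-methylbut-2-en-1-yl)oxy]phenyl}-2-oxoethoxy)-4-(methoxymethoxy)benzaldehyde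
Product: 10 (3R)-3-{2,3-bis(methoxymethoxy)-4-[(3-methylbut-2-en-1-yl)oxy]phenyl}-3-hydroxy-7-(methoxymethoxy)-2,3-dihydro-4H-chromen-4-one
Conditions: (5aR,10bS)-2-(pentafluorophenyl)-5a,10b-dihydro-4H,6H-indeno[2,1-b][1,2,4]triazolo[4,3-d][1,4]oxazin-2-ium tetrafluoroborate (C18H11BF9N3O, 10 mol %), Et3N (10 mol %), toluene, rt, argon
Reagents that add atoms: none
Why: N-Heterocyclic-carbene-catalysed enantioselective intramolecular crossed aldehyde–ketone benzoin reaction, in which the carbene adds to the aldehyde, the Breslow intermediate attacks the aryl ketone in a 6-exo-trig closure that forms the C3–C4 bond of ring C, and the fused aminoindanol backbone of the catalyst shields one face so that the C3 carbinol is set as (R).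

Step 7
Reactants: 10 (3R)-3-{2,3-bis(methoxymethoxy)-4-[(3-methylbut-2-en-1-yl)oxy]phenyl}-3-hydroxy-7-(methoxymethoxy)-2,3-dihydro-4H-chromen-4-one
Product: 12 (3R)-3-hydroxy-3-[4-hydroxy-2,3-bis(methoxymethoxy)-5-(2-methylbut-3-en-2-yl)phenyl]-7-(methoxymethoxy)-2,3-dihydro-4H-chromen-4-one, via ortho-dienone tautomer 11 (not isolated)
Conditions: EtOH–H2O (4:1), degassed, 2,6-lutidine (0.1 equiv), sealed tube, 130 °C
Reagents that add atoms: none
Why: Heating the aryl 3,3-dimethylallyl ether drives a concerted, chair-like [3,3]-sigmatropic shift (aromatic Claisen rearrangement) in which the O–CH2 bond breaks while the dimethyl-substituted allyl terminus bonds to C5′, giving ortho-dienone 11, which enolises to phenol 12; allyl inversion is what places the quaternary carbon on the ring. The closest known reaction type is the ortho-Claisen rearrangement of aryl prenyl ethers to 2-(1,1-dimethylallyl)phenols run in aqueous alcohol, where hydrogen bonding to the ether oxygen lowers the temperature needed; a Lewis-acid catalyst is left out on purpose, because the only chelating site of 10 is the C3-OH/C4=O ketol and not the C4′ ether, so a bound Lewis acid would favour ionisation of the prenyl group and rearrangement of the ketol. No ring is closed, the six-membered transition state being transient, and no stereocentre is created, since the sp3 ring carbon of 11 is lost on tautomerisation and the quaternary C3 carbinol takes no part. The step needs regioselectivity for C5′, which the substrate secures because C3′ carries a methoxymethoxy group and the para carbon C1′ carries C3, so shifts to those carbons give dienones that cannot aromatise and revert. It also needs the [3,3] path to win over ionic [1,3] migration and the reaction to stop at 12, which the neutral acid-free medium, the moderate temperature and direct methylation in step 8 are meant to secure.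

Step 8
Reactants: 12 (3R)-3-hydroxy-3-[4-hydroxy-2,3-bis(methoxymethoxy)-5-(2-methylbut-3-en-2-yl)phenyl]-7-(methoxymethoxy)-2,3-dihydro-4H-chromen-4-one
Product: 13 (3R)-3-hydroxy-3-[4-methoxy-2,3-bis(methoxymethoxy)-5-(2-methylbut-3-en-2-yl)phenyl]-7-(methoxymethoxy)-2,3-dihydro-4H-chromen-4-one
Conditions: MeI (5 equiv), K2CO3 (3 equiv), DMF, rt
Reagents that add atoms: iodomethane, CI
Why: Williamson O-methylation, in which only the phenol is acidic enough for K2CO3, so the hindered C4′ phenoxide is methylated by the small electrophile while the tertiary C3 alcohol, which has no α-hydrogen and cannot epimerise, is left untouched.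

Step 9
Reactants: 13 (3R)-3-hydroxy-3-[4-methoxy-2,3-bis(methoxymethoxy)-5-(2-methylbut-3-en-2-yl)phenyl]-7-(methoxymethoxy)-2,3-dihydro-4H-chromen-4-one
Product: 14 (3R)-3-[2,3-dihydroxy-4-methoxy-5-(2-methylbut-3-en-2-yl)phenyl]-3,7-dihydroxy-2,3-dihydro-4H-chromen-4-one
Conditions: HCl (1.25 M in MeOH), 0 °C to rt
Reagents that add atoms: none
Why: Acid-catalysed acetal exchange (MOM cleavage), in which the three aryl methoxymethyl ethers transfer their formaldehyde unit to methanol under dilute HCl at or below room temperature, conditions under which the aryl methyl ether, the monosubstituted alkene and the tertiary alcohol (its ionisation disfavoured by the adjacent carbonyl) should persist.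

**Compound list**
1 | 2,3,4-trihydroxyacetophenone (gallacetophenone) | CC(=O)c1ccc(O)c(O)c1O | starting material
2 | prenyl bromide (1-bromo-3-methylbut-2-ene) | CC(C)=CCBr | starting material
3 | 1-{2,3-dihydroxy-4-[(3-methylbut-2-en-1-yl)oxy]phenyl}ethan-1-one | CC(=O)c1ccc(OCC=C(C)C)c(O)c1O | intermediate
4 | 1-{2,3-bis(methoxymethoxy)-4-[(3-methylbut-2-en-1-yl)oxy]phenyl}ethan-1-one | CC(=O)c1ccc(OCC=C(C)C)c(OCOC)c1OCOC | intermediate
5 | {[1-{2,3-bis(methoxymethoxy)-4-[(3-methylbut-2-en-1-yl)oxy]phenyl}ethenyl]oxy}trimethylsilane | C=C(O[Si](C)(C)C)c1ccc(OCC=C(C)C)c(OCOC)c1OCOC | intermediate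
6 | 2-bromo-1-{2,3-bis(methoxymethoxy)-4-[(3-methylbut-2-en-1-yl)oxy]phenyl}ethan-1-one | BrCC(=O)c1ccc(OCC=C(C)C)c(OCOC)c1OCOC | intermediate
7 | 2,4-dihydroxybenzaldehyde | O=Cc1ccc(O)cc1O | starting material
8 | 2-hydroxy-4-(methoxymethoxy)benzaldehyde | O=Cc1ccc(OCOC)cc1O | intermediate
9 | 2-(2-{2,3-bis(methoxymethoxy)-4-[(3-methylbut-2-en-1-yl)oxy]phenyl}-2-oxoethoxy)-4-(methoxymethoxy)benzaldehyde | O=Cc1ccc(OCOC)cc1OCC(=O)c1ccc(OCC=C(C)C)c(OCOC)c1OCOC | intermediate
10 | (3R)-3-{2,3-bis(methoxymethoxy)-4-[(3-methylbut-2-en-1-yl)oxy]phenyl}-3-hydroxy-7-(methoxymethoxy)-2,3-dihydro-4H-chromen-4-one | CC(C)=CCOc1ccc([C@@]2(O)COc3cc(OCOC)ccc3C2=O)c(OCOC)c1OCOC | intermediate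
11 | (3R)-3-hydroxy-7-(methoxymethoxy)-3-[5,6-bis(methoxymethoxy)-3-(2-methylbut-3-en-2-yl)-4-oxocyclohexa-1,5-dien-1-yl]-2,3-dihydro-4H-chromen-4-one (either configuration at the ring sp3 carbon) | C=CC(C)(C)C1C=C([C@@]2(O)COc3cc(OCOC)ccc3C2=O)C(OCOC)=C(OCOC)C1=O | intermediate
12 | (3R)-3-hydroxy-3-[4-hydroxy-2,3-bis(methoxymethoxy)-5-(2-methylbut-3-en-2-yl)phenyl]-7-(methoxymethoxy)-2,3-dihydro-4H-chromen-4-one | C=CC(C)(C)c1cc([C@@]2(O)COc3cc(OCOC)ccc3C2=O)c(OCOC)c(OCOC)c1O | intermediate
13 | (3R)-3-hydroxy-3-[4-methoxy-2,3-bis(methoxymethoxy)-5-(2-methylbut-3-en-2-yl)phenyl]-7-(methoxymethoxy)-2,3-dihydro-4H-chromen-4-one | C=CC(C)(C)c1cc([C@@]2(O)COc3cc(OCOC)ccc3C2=O)c(OCOC)c(OCOC)c1OC | intermediate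
14 | (3R)-3-[2,3-dihydroxy-4-methoxy-5-(2-methylbut-3-en-2-yl)phenyl]-3,7-dihydroxy-2,3-dihydro-4H-chromen-4-one | C=CC(C)(C)c1cc([C@@]2(O)COc3cc(O)ccc3C2=O)c(O)c(O)c1OC | target

**Count**
Total steps: 9. Longest linear sequence: 8 steps (steps 1, 2, 3, 5, 6, 7, 8 and 9 from gallacetophenone 1; step 4 is a one-step branch).

**Steps most likely to fail**

Step 7 (key step). The allylic C–O bond may break heterolytically instead of migrating in concert, which would lead to loss of the prenyl group or a linear [1,3] product. The ortho-allylphenol may also rearrange further or close onto its alkene, and the acetals may hydrolyse at 130 °C. The fallback moves the same rearrangement to a stage that carries neither the ketol nor the stereocentre. Ketone 4 is heated in N,N-diethylaniline at about 190 °C and should pass through 4-acetyl-2,3-bis(methoxymethoxy)-6-(2-methylbut-3-en-2-yl)cyclohexa-2,4-dien-1-one F1 to 1-[4-hydroxy-2,3-bis(methoxymethoxy)-5-(2-methylbut-3-en-2-yl)phenyl]ethan-1-one F2. Methylation with MeI and K2CO3 in DMF should give 1-[4-methoxy-2,3-bis(methoxymethoxy)-5-(2-methylbut-3-en-2-yl)phenyl]ethan-1-one F3. Treatment with LiN(SiMe3)2 and Me3SiCl should give ({1-[4-methoxy-2,3-bis(methoxymethoxy)-5-(2-methylbut-3-en-2-yl)phenyl]ethenyl}oxy)trimethylsilane F4, which NBS should convert in the same flask into 2-bromo-1-[4-methoxy-2,3-bis(methoxymethoxy)-5-(2-methylbut-3-en-2-yl)phenyl]ethan-1-one F5. Alkylation of phenol 8 with F5 (K2CO3, acetone, rt) should give 2-{2-[4-methoxy-2,3-bis(methoxymethoxy)-5-(2-methylbut-3-en-2-yl)phenyl]-2-oxoethoxy}-4-(methoxymethoxy)benzaldehyde F6. The carbene-catalysed benzoin reaction of step 6 applied to F6 should then give 13 directly, where the route is rejoined.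

Step 6. Facial selectivity may be poor when the Breslow intermediate attacks the hindered, electron-rich, ortho-substituted aryl ketone, and a slow closure would leave room for base-mediated aldol cyclisation. The fallback gives up asymmetric catalysis for resolution. From 9, the achiral carbene generated from 3-ethyl-5-(2-hydroxyethyl)-4-methylthiazolium bromide (C8H14BrNOS) and DBU in t-BuOH at 40 °C should close ring C to rac-3-{2,3-bis(methoxymethoxy)-4-[(3-methylbut-2-en-1-yl)oxy]phenyl}-3-hydroxy-7-(methoxymethoxy)-2,3-dihydro-4H-chromen-4-one F7. F7 is separated by preparative chromatography on an amylose tris(3,5-dimethylphenylcarbamate) phase. The (R)-enantiomer is 10, where the route is rejoined, and the (3S)-3-{2,3-bis(methoxymethoxy)-4-[(3-methylbut-2-en-1-yl)oxy]phenyl}-3-hydroxy-7-(methoxymethoxy)-2,3-dihydro-4H-chromen-4-one F8 is set aside.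

Step 9. Under protic acid the tertiary benzylic C3–OH bond may ionise, assisted by the electron-rich ring B, which would lead to dehydration towards the isoflavone or to solvolysis; the vinyl group may also be protonated. The fallback replaces protic solvolysis by a buffered, aprotic exchange of acetal for silyl ether. From 13, Me3SiOTf and 2,2′-bipyridyl in MeCN at 0 °C should convert the three aryl MOM ethers into aryl trimethylsilyl ethers and silylate the C3 hydroxyl, giving (3R)-3-[4-methoxy-5-(2-methylbut-3-en-2-yl)-2,3-bis(trimethylsilyloxy)phenyl]-3,7-bis(trimethylsilyloxy)-2,3-dihydro-4H-chromen-4-one F9 after aqueous work-up at low temperature. Bu4NF buffered with AcOH in THF at 0 °C should then remove the four silyl groups and give 14, where the route is rejoined.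

**Further compounds**
F1 | step 7 | 4-acetyl-2,3-bis(methoxymethoxy)-6-(2-methylbut-3-en-2-yl)cyclohexa-2,4-dien-1-one | CC(=O)C1=CC(C(C)(C)C=C)C(=O)C(OCOC)=C1OCOC
F2 | step 7 | 1-[4-hydroxy-2,3-bis(methoxymethoxy)-5-(2-methylbut-3-en-2-yl)phenyl]ethan-1-one | CC(=O)c1cc(C(C)(C)C=C)c(O)c(OCOC)c1OCOC
F3 | step 7 | 1-[4-methoxy-2,3-bis(methoxymethoxy)-5-(2-methylbut-3-en-2-yl)phenyl]ethan-1-one | CC(=O)c1cc(C(C)(C)C=C)c(OC)c(OCOC)c1OCOC
F4 | step 7 | ({1-[4-methoxy-2,3-bis(methoxymethoxy)-5-(2-methylbut-3-en-2-yl)phenyl]ethenyl}oxy)trimethylsilane | C=C(O[Si](C)(C)C)c1cc(C(C)(C)C=C)c(OC)c(OCOC)c1OCOC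
F5 | step 7 | 2-bromo-1-[4-methoxy-2,3-bis(methoxymethoxy)-5-(2-methylbut-3-en-2-yl)phenyl]ethan-1-one | BrCC(=O)c1cc(C(C)(C)C=C)c(OC)c(OCOC)c1OCOC
F6 | step 7 | 2-{2-[4-methoxy-2,3-bis(methoxymethoxy)-5-(2-methylbut-3-en-2-yl)phenyl]-2-oxoethoxy}-4-(methoxymethoxy)benzaldehyde | O=Cc1ccc(OCOC)cc1OCC(=O)c1cc(C(C)(C)C=C)c(OC)c(OCOC)c1OCOC
F7 | step 6 | rac-3-{2,3-bis(methoxymethoxy)-4-[(3-methylbut-2-en-1-yl)oxy]phenyl}-3-hydroxy-7-(methoxymethoxy)-2,3-dihydro-4H-chromen-4-one | CC(C)=CCOc1ccc(C2(O)COc3cc(OCOC)ccc3C2=O)c(OCOC)c1OCOC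
F8 | step 6 | (3S)-3-{2,3-bis(methoxymethoxy)-4-[(3-methylbut-2-en-1-yl)oxy]phenyl}-3-hydroxy-7-(methoxymethoxy)-2,3-dihydro-4H-chromen-4-one | CC(C)=CCOc1ccc([C@]2(O)COc3cc(OCOC)ccc3C2=O)c(OCOC)c1OCOC
F9 | step 9 | (3R)-3-[4-methoxy-5-(2-methylbut-3-en-2-yl)-2,3-bis(trimethylsilyloxy)phenyl]-3,7-bis(trimethylsilyloxy)-2,3-dihydro-4H-chromen-4-one | C=CC(C)(C)c1cc([C@@]2(O[Si](C)(C)C)COc3cc(O[Si](C)(C)C)ccc3C2=O)c(O[Si](C)(C)C)c(O[Si](C)(C)C)c1OC
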